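Conventions used throughout: eremophilane numbering (ring A = C1–C5 and C10; ring B = C5–C10; C14 = methyl on C5; C15 = methyl on C4); β is the face of ring A that carries C14; "decal-" means the decalin (bicyclo[4.4.0]decane) skeleton with this numbering.

## Analysis of the target

Septeremophilane G (34) is a trinor-eremophilane: a twelve-carbon decalin core whose O3 is esterified with (2E,4E,6S)-6-methylocta-2,4-dienoic acid. Ring B is a flat, cross-conjugated 7-hydroxy-6,9(10)-dien-8-one (a diosphenol), so the ring fusion carries no stereocentre. The four core stereocentres are contiguous on ring A: C2 (R, α-OH), C3 (R, β-O-acyl), C4 (R, β-methyl) and quaternary C5 (S, β-methyl); the fifth (S) lies remote in the side chain. Because planar ring B holds C6 equatorial on ring A, C14 is axial, C15 equatorial and the two oxygens are trans-diaxial, with O3 syn-axial to C14. The acylated hydroxyl is therefore the more hindered one. Sensitive groups are the acidic, oxidisable diosphenol, the dienone (Michael acceptor, prone to dienone–phenol rearrangement in strong acid), the dienoate with its ε-stereocentre, and C4, which can epimerise whenever C3 is a ketone. The hard problems are the quaternary C5 next to tertiary C4 (vicinal cis-methyls) without a fusion stereocentre to steer them, and telling two neighbouring secondary hydroxyls apart. The strategy rests on C10: it is sp2 in 34, yet it is the atom that ties C5 to the C9–C8–C7–C6 chain of ring B. A temporary C10–H stereocentre can therefore pass its configuration to C5 in a ring closure onto a C4=C5 enone and then be removed by dehydrogenation.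

## Retrosynthetic reasoning

Ester and silyl groups. The C3–O acyl bond of 34 is cut last, giving alcohol 25 and acid 31 (through 33). The dienoate tolerates neither strong base nor oxidants, so it should arrive after all enolate and oxidation chemistry. O2 and O7 are silylated so that only the hindered O3 can be acylated, and one fluoride treatment then frees both. Acid 31 is cut at its C4=C5 olefin into phosphonate 27 and the aldehyde 28 derived from alcohol 26, which supplies the side-chain stereocentre.

Ring-A oxygens. In 25 → 24 → 23 → 21 the C3–H bond and then the C2–O bond are removed. Forward, an enolate oxidation must place oxygen on the α face of C2, and a hydride must reach C3 from the same face. Both are favoured by the chair that ring B imposes: the electrophile enters axially at C2, and the axial C14 blocks the β face of C3. The C2 hydroxyl can in addition deliver the hydride.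

Ring-B oxygen. In 21 → 20 → 19 → 18 → 17 the C7–O bond is traced to an epoxide on the less substituted enone arm of a cross-conjugated dienone. This is placed after the C9=C10 olefin is present, because then only one enol tautomer of the 7,8-dioxygenated ring is possible. C3 stays masked as a dioxolane through this phase, which confines enolisation to ring B and keeps C4 from epimerising.

The C9=C10 olefin. 17 → 15 → 14 removes the olefin and restores a C10–H. Forward this is a dehydrogenation of the ring-B enone on its α′ side; it deletes the stereocentre that has done its work.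

Key disconnection. 14 → 13 cuts the C5–C6 bond (and the C4–H bond). This is the cut that removes ring B, the quaternary centre and the C4 centre together and leaves a planar tetrasubstituted enone with a single stereocentre. Forward, a C6 alkenyl–metal species must add across C4=C5 from the face on which its tether hangs, and the resulting C4–metal bond must be reduced.

The iodoenone arm. 13 → 12 → 11 → 9 + 10 removes the C6–I bond (hydroiodination of a terminal ynone, which must give the Z isomer) and the C7–C8 bond (acetylide addition to an aldehyde, then oxidation).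

Ring A and C10. 9 → 8 → 6 → 5 → 2 + 3 → 1 cuts the terminal olefin carbon (oxidative cleavage), the C5–C14 bond (methyl addition to a vinylogous ester followed by transposition) and the C10–C9 bond (enantioselective decarboxylative allylation at the α′ carbon). All of this is standard chemistry on a cheap dione, so the risk is concentrated in the ring closure.

## Alternatives that were turned down

Alternative 1: Both ring-B bonds C5–C10 and C6–C7 are cut in an intramolecular Diels–Alder reaction. Trienone A1 carries a 2-silyloxydiene (C7–C10) and an isopropenyl ketone (C5=C6, carbonyl at C4), joined by a four-atom tether that already bears O2 and O3 as a trans-dioxolane from a chiral-pool diol. Heating or a Lewis acid would give the cis-fused silyl enol ether A2.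
- For it: two bonds, ring B and the quaternary centre form in one step, and the O2/O3 pair is bought with the right relative and absolute configuration. On that point it is stronger than the chosen route, which needs three late steps for these oxygens.
- Against it: C15 is absent from A2 and would have to be grafted onto the C4 ketone, which sits between quaternary C5 and the epimerisable, oxygenated C3. The trans-fused dioxolane stiffens the tether, and neither its stereocentres nor an endo/exo preference clearly fixes the face at C5. Silyloxydiene and acetonide are labile to Lewis acids. O2 and O3 emerge undifferentiated although only the hindered one is to be acylated. Ring B arrives saturated at C6–C7 and needs more oxidation than 14.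
- In comparison, the chosen route lets one stereocentre decide C5 through a geometric necessity and delivers C15 and the C6=C7 olefin in the same step.

Alternative 2: The C1–C10 bond of ring A is cut. Cathodic reduction of the redox-active ester A3 would release CO2 and a primary C1 radical, which adds 6-exo to one of the two enone arms of a 4,4-disubstituted cyclohexa-2,5-dienone; reduction and protonation at C9 give A4.
- For it: A4 is in effect 14 with O2 and O3 already in place and the ring-B enone intact. On endgame economy it is stronger than the chosen route.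
- Against it: the C2–C3–C4 triad must be built on an open chain attached directly to the quaternary dienone carbon, so the difficult C4/C5 relationship is moved into the precursor synthesis, not solved. Which diastereotopic arm is attacked depends on modest conformational preferences of a flexible chain. The dienone is itself reducible at the cathode, which narrows the potential window. O2 and O3 are again undifferentiated.
- In comparison, the chosen route offers a precursor (13) with a single stereocentre, eight steps from a commodity dione, and a face selection at C5 that follows from ring geometry and not from a choice between two similar arms.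

Alternative 3: The C1–C2 bond of ring A is cut in an intramolecular vinylogous Mukaiyama aldol reaction. A Lewis acid activates the aldehyde of A5, the exocyclic terminus C1 of the silyl dienol ether attacks C2, and A6 results with the ring-B enone restored.
- For it: A6 has the C9=C10 olefin where the target needs it, and O2 (free) and O3 (protected) are already distinguished. On both points it is stronger than the chosen route, which must dehydrogenate and must differentiate the diol.
- Against it: A5 requires C3, C4 and quaternary C5 contiguous on a cyclohexenone before the key step, so the central difficulty again falls on the precursor. The C2 configuration (trans-diaxial to O3) depends on a weakly biased cyclic transition state. The product is a δ-hydroxy enone that can lose O2 by vinylogous elimination under the Lewis acid. The C7 oxygen and the C6=C7 olefin remain to be installed.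
- In comparison, the chosen strategy makes the C4/C5 pair and ring B in one operation from a flat enone and pays for it with a longer ring-A endgame.

Key step: step 9

Assumption: the (R,R)-enantiomer of the ANDEN-phenyl Trost ligand is taken to deliver the (R)-configured allyl compound 6; should the sense of induction be opposite, the (S,S)-ligand is used with no other change.

## Route

Step 1
Reactants: 1 2-methylcyclohexane-1,3-dione
Product: 2 3-isobutoxy-2-methylcyclohex-2-en-1-one
Conditions: i-BuOH, p-TsOH·H2O (cat.), toluene, reflux, Dean–Stark
Reagents that add atoms: 2-methylpropan-1-ol, CC(C)CO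
Why: Acid-catalysed vinylogous esterification of a symmetrical cyclic 1,3-dione, driven by azeotropic removal of water; only one constitutional product can form.

Step 2
Reactants: 2 3-isobutoxy-2-methylcyclohex-2-en-1-one; 3 allyl chloroformate
Product: 5 allyl 5-isobutoxy-6-methylcyclohexa-1,5-dien-1-yl carbonate, via lithium dienolate 4 (not isolated)
Conditions: LiN(i-Pr)2 (LDA), THF, −78 °C; TMEDA, then ClCO2CH2CH=CH2, −78 → 0 °C
Reagents that add atoms: none
Why: Kinetic deprotonation of a vinylogous ester occurs at the α′ carbon, and the TMEDA-solvated lithium enolate is acylated on oxygen by the hard chloroformate, giving the allyl enol carbonate needed for decarboxylative allylation.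

Step 3
Reactants: 5 allyl 5-isobutoxy-6-methylcyclohexa-1,5-dien-1-yl carbonate
Product: 6 (R)-6-allyl-3-isobutoxy-2-methylcyclohex-2-en-1-one
Conditions: Pd2(dba)3·CHCl3 (2.5 mol %), (R,R)-ANDEN-phenyl Trost ligand (6 mol %), 1,4-dioxane, 23 °C
Reagents that add atoms: none
Why: Tsuji–Trost decarboxylative asymmetric allylic alkylation: ionisation and loss of CO2 give an enolate/π-allylpalladium pair that recombines at the α′ carbon inside the chiral pocket, setting the future C10 (R). The neutral medium, in which the enolate exists only next to its electrophile, should prevent racemisation and double allylation of the α′-tertiary centre.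

Step 4
Reactants: 6 (R)-6-allyl-3-isobutoxy-2-methylcyclohex-2-en-1-one
Product: 8 (R)-4-allyl-2,3-dimethylcyclohex-2-en-1-one, via tertiary allylic alcohol 7 (not isolated)
Conditions: MeLi, Et2O, −78 → 0 °C; then 1 M HCl, THF, 0 → 23 °C
Reagents that add atoms: methyllithium, [Li]C; water, O
Why: Stork–Danheiser transposition: 1,2-addition to the vinylogous ester carbonyl, then acid hydrolysis of the enol ether with loss of isobutanol and water gives the transposed enone that carries C14. The stereocentre becomes the γ carbon and is not touched, since material that is enolised and not alkylated only returns starting ketone.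

Step 5
Reactants: 8 (R)-4-allyl-2,3-dimethylcyclohex-2-en-1-one
Product: 9 (R)-2-(2,3-dimethyl-4-oxocyclohex-2-en-1-yl)acetaldehyde
Conditions: OsO4 (2 mol %), NaIO4 (4 equiv), 2,6-lutidine, dioxane–H2O (3:1), 23 °C
Reagents that add atoms: osmium tetroxide, O=[Os](=O)(=O)=O; sodium periodate, [Na+].[O-]I(=O)(=O)=O
Why: Lemieux–Johnson cleavage: OsO4 dihydroxylates the monosubstituted olefin far faster than the electron-poor tetrasubstituted enone olefin, and periodate cleaves the diol; lutidine limits over-oxidation.

Step 6
Reactants: 9 (R)-2-(2,3-dimethyl-4-oxocyclohex-2-en-1-yl)acetaldehyde; 10 ethynylmagnesium bromide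
Product: 11 (4R)-4-(2-hydroxybut-3-yn-1-yl)-2,3-dimethylcyclohex-2-en-1-one (carbinol epimers)
Conditions: HC≡CMgBr (1.1 equiv), THF, −78 → −40 °C; NH4Cl (aq)
Reagents that add atoms: none
Why: Grignard 1,2-addition; the aldehyde is far more electrophilic than the hindered, conjugated, α-substituted ring ketone, and the new carbinol centre is removed in the next step.

Step 7
Reactants: 11 (4R)-4-(2-hydroxybut-3-yn-1-yl)-2,3-dimethylcyclohex-2-en-1-one
Product: 12 (R)-2,3-dimethyl-4-(2-oxobut-3-yn-1-yl)cyclohex-2-en-1-one
Conditions: Dess–Martin periodinane, CH2Cl2, 0 → 23 °C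
Reagents that add atoms: none
Why: Dess–Martin oxidation of a propargylic alcohol to the ynone without base, so neither the γ-stereocentre nor the terminal alkyne is disturbed.

Step 8
Reactants: 12 (R)-2,3-dimethyl-4-(2-oxobut-3-yn-1-yl)cyclohex-2-en-1-one
Product: 13 (R)-4-[(Z)-4-iodo-2-oxobut-3-en-1-yl]-2,3-dimethylcyclohex-2-en-1-one
Conditions: NaI, AcOH, 23 °C, dark
Reagents that add atoms: sodium iodide, [Na+].[I-]
Why: Conjugate hydroiodination of a terminal ynone: iodide adds to the alkyne terminus and the allenol is protonated in the plane anti to iodine, so the kinetic (Z)-β-iodoenone should result. The tetrasubstituted ring enone does not add HI irreversibly.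

Step 9
Reactants: 13 (R)-4-[(Z)-4-iodo-2-oxobut-3-en-1-yl]-2,3-dimethylcyclohex-2-en-1-one
Product: 14 cis-fused 4β,5β-dimethyl-10β-H-decal-6-ene-3,8-dione [(1R,4aR,8aR)-1,8a-dimethyl-1,3,4,4a,5,8a-hexahydronaphthalene-2,6-dione]
Conditions: Pd(OAc)2 (10 mol %), PPh3 (20 mol %), HCO2Na (1.5 equiv), Bu4NCl (1 equiv), dry DMF, 80 °C
Reagents that add atoms: none
Why: Pd(OAc)2 is reduced by PPh3 to zerovalent palladium, which inserts into the C6–I bond with retention to give a (Z)-alkenyl complex of divalent palladium held by chelation to the C8 carbonyl. Syn migratory insertion of the C4=C5 olefin follows, C6 bonding to the β-carbon C5; the closest known reaction type is the intramolecular reductive Heck (conjugate) cyclisation of alkenyl halides onto β,β-disubstituted enones that forms quaternary centres. Ring B closes in a 6-exo-trig mode (C5 inside the new ring, C4 outside). C5 is controlled by C10: the three-atom link C9–C8–C7 can bring C6 to C5 only on the face of ring A from which it hangs, so the fusion must be cis and C14 is forced onto the face of H10. C4 is controlled by the syn addition to an olefin whose two methyl groups are cis: palladium arrives on the face of C6 and C15 moves to the face of C14; in the aprotic medium formate replaces iodide, loses CO2 and the hydride is transferred to C4 with retention. The step needs cyclisation to outrun hydride transfer to the alkenylpalladium (intramolecularity, chloride, and the low solubility of HCO2Na in DMF keep the hydride concentration small) and needs reduction to outrun β-hydride elimination toward C15 (an α-palladated ketone and its oxa-π-allyl form eliminate slowly). An (E)-alkenyl isomer cannot reach C5, and the ring-B enone is left intact because the palladium hydride is consumed by reductive elimination.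

Step 10
Reactants: 14 cis-fused 4β,5β-dimethyl-10β-H-decal-6-ene-3,8-dione
Product: 15 3,3-ethylenedioxy-4β,5β-dimethyl-10β-H-decal-6-en-8-one (C3 dioxolane of 14)
Conditions: Me3SiOCH2CH2OSiMe3, Me3SiOTf (5 mol %), CH2Cl2, −78 → −20 °C; pyridine quench
Reagents that add atoms: 1,2-bis(trimethylsilyloxy)ethane, C[Si](C)(C)OCCO[Si](C)(C)C
Why: Noyori ketalisation: the saturated C3 ketone reacts much faster than the conjugated C8 ketone. The cold aprotic conditions avoid enolisation toward C4 and migration of the ring-B olefin, so the C4 configuration is locked here.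

Step 11
Reactants: 15 3,3-ethylenedioxy-4β,5β-dimethyl-10β-H-decal-6-en-8-one
Product: 17 3,3-ethylenedioxy-4β,5β-dimethyldecala-6,9(10)-dien-8-one, via trimethylsilyl dienol ether 16 (not isolated)
Conditions: Me3SiCl, LiN(i-Pr)2 (LDA), THF, −78 °C (in situ quench); then Pd(OAc)2 (1.05 equiv), MeCN, 23 °C
Reagents that add atoms: none
Why: Kinetic α′-deprotonation of the enone at C9 (C5 has no hydrogen) gives the 2-silyloxydiene. Saegusa–Ito oxidation then palladates C9 and eliminates H10, forming the C9=C10 olefin and removing the C10 stereocentre once it has set C5.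

Step 12
Reactants: 17 3,3-ethylenedioxy-4β,5β-dimethyldecala-6,9(10)-dien-8-one
Product: 18 6,7-epoxy-3,3-ethylenedioxy-4β,5β-dimethyldecal-9(10)-en-8-one (epoxide expected anti to C14; configuration immaterial)
Conditions: 30% H2O2, NaOH (0.3 equiv), MeOH, 0 °C
Reagents that add atoms: hydrogen peroxide, OO
Why: Weitz–Scheffer nucleophilic epoxidation: hydroperoxide adds to the β-CH carbon C6 of the disubstituted enone arm much faster than to the fully substituted C10, the selectivity known for steroidal 1,4-dien-3-ones. Both epoxide carbons become sp2 in the next step.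

Step 13
Reactants: 18 6,7-epoxy-3,3-ethylenedioxy-4β,5β-dimethyldecal-9(10)-en-8-one
Product: 19 3,3-ethylenedioxy-7-hydroxy-4β,5β-dimethyldecala-6,9(10)-dien-8-one
Conditions: KOH (3 equiv), H2O–dioxane (1:2), 60 °C; NaH2PO4 to pH 6–7
Reagents that add atoms: potassium hydroxide, [K+].[OH-]
Why: Base-mediated isomerisation of an α,β-epoxy ketone to a diosphenol: hydroxide opens the epoxide at the carbonyl-activated C7, and the β-hydroxy ketone loses the C6 oxygen by E1cB (so the C7 oxygen of 19 is the hydroxide oxygen). Because C9 is already sp2, the enol can only lie toward C6, and a single cross-conjugated tautomer should form.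

Step 14
Reactants: 19 3,3-ethylenedioxy-7-hydroxy-4β,5β-dimethyldecala-6,9(10)-dien-8-one
Product: 20 3,3-ethylenedioxy-4β,5β-dimethyl-7-triisopropylsilyloxydecala-6,9(10)-dien-8-one
Conditions: i-Pr3SiCl, imidazole, DMF, 23 °C
Reagents that add atoms: chlorotriisopropylsilane, CC(C)[Si](Cl)(C(C)C)C(C)C
Why: O-silylation of the acidic enol hydroxyl under conditions that leave the dioxolane alone; the bulky silyl enol ether protects the diosphenol from base, hydride and acylating agents in the steps that follow.

Step 15
Reactants: 20 3,3-ethylenedioxy-4β,5β-dimethyl-7-triisopropylsilyloxydecala-6,9(10)-dien-8-one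
Product: 21 4β,5β-dimethyl-7-triisopropylsilyloxydecala-6,9(10)-diene-3,8-dione
Conditions: PPTS, acetone–H2O (10:1), 45 °C
Reagents that add atoms: water, O
Why: Mild acid hydrolysis of a dioxolane that is strained by a syn-axial contact with C14; the triisopropylsilyl enol ether and the dienone tolerate pyridinium tosylate, and such weak acid should not enolise C3 toward the hindered C4.

Step 16
Reactants: 21 4β,5β-dimethyl-7-triisopropylsilyloxydecala-6,9(10)-diene-3,8-dione
Product: 23 2α-hydroxy-4β,5β-dimethyl-7-triisopropylsilyloxydecala-6,9(10)-diene-3,8-dione, via sodium enolate 22 (not isolated)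
Conditions: NaN(SiMe3)2, THF, −78 °C; 2-(phenylsulfonyl)-3-phenyloxaziridine, −78 °C; NH4Cl (aq)
Reagents that add atoms: 2-(phenylsulfonyl)-3-phenyloxaziridine, O=S(=O)(N1OC1c1ccccc1)c1ccccc1
Why: Kinetic enolisation of the C3 ketone at the CH2 carbon C2 (C4–H is flanked by the quaternary centre, and the dienone has only remote γ-hydrogens out of reach of the carbonyl-bound base), followed by Davis oxaziridine hydroxylation. The oxidant should enter axially on the α face, which leads directly to the chair and avoids the face shielded by axial C14, giving the 2α-alcohol.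

Step 17
Reactants: 23 2α-hydroxy-4β,5β-dimethyl-7-triisopropylsilyloxydecala-6,9(10)-diene-3,8-dione
Product: 24 2α,3β-dihydroxy-4β,5β-dimethyl-7-triisopropylsilyloxydecala-6,9(10)-dien-8-one
Conditions: Me4NBH(OAc)3, MeCN–AcOH (1:1), −30 → 0 °C
Reagents that add atoms: none
Why: Hydroxyl-directed (Evans–Saksena type) reduction: the 2α-hydroxyl binds boron and delivers hydride to the α face of C3, giving the trans-diol with the 3β-hydroxyl. The same face is the one left open to any external hydride because axial C14 blocks the β trajectory, and the dienone ketone, which has no directing hydroxyl, is not reduced by this reagent.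

Step 18
Reactants: 24 2α,3β-dihydroxy-4β,5β-dimethyl-7-triisopropylsilyloxydecala-6,9(10)-dien-8-one
Product: 25 3β-hydroxy-4β,5β-dimethyl-2α-triethylsilyloxy-7-triisopropylsilyloxydecala-6,9(10)-dien-8-one
Conditions: Et3SiCl (1.1 equiv), imidazole, CH2Cl2, −20 → 0 °C
Reagents that add atoms: chlorotriethylsilane, CC[Si](Cl)(CC)CC
Why: Selective silylation of the less hindered hydroxyl: O3 is flanked by the C4 methyl and is syn-axial to C14, whereas O2 has only a CH2 neighbour.

Step 19
Reactants: 26 (S)-2-methylbutan-1-ol; 27 triethyl (E)-4-phosphonocrotonate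
Product: 30 ethyl (2E,4E,6S)-6-methylocta-2,4-dienoate, via (S)-2-methylbutanal 28 (not isolated), via lithiated phosphonate 29 (not isolated)
Conditions: Dess–Martin periodinane, CH2Cl2, 0 °C; filtered, dried solution added to 27 + LiN(SiMe3)2, THF, −78 → 0 °C
Reagents that add atoms: none
Why: Base-free Dess–Martin oxidation gives the volatile, epimerisable aldehyde, which is consumed at once in a vinylogous Horner–Wadsworth–Emmons olefination. The stabilised anion at low temperature should leave the α-stereocentre intact and give mainly the (2E,4E)-dienoate.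

Step 20
Reactants: 30 ethyl (2E,4E,6S)-6-methylocta-2,4-dienoate
Product: 31 (2E,4E,6S)-6-methylocta-2,4-dienoic acid
Conditions: LiOH, THF–MeOH–H2O, 23 °C; 1 M HCl to pH 3
Reagents that add atoms: lithium hydroxide, [Li+].[OH-]
Why: Saponification; the ε-hydrogen of the dienoate is not acidic enough under aqueous hydroxide at room temperature for the stereocentre or the olefin geometry to be at risk.

Step 21
Reactants: 25 3β-hydroxy-4β,5β-dimethyl-2α-triethylsilyloxy-7-triisopropylsilyloxydecala-6,9(10)-dien-8-one; 31 (2E,4E,6S)-6-methylocta-2,4-dienoic acid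
Product: 33 4β,5β-dimethyl-3β-[(2E,4E,6S)-6-methylocta-2,4-dienoyloxy]-2α-triethylsilyloxy-7-triisopropylsilyloxydecala-6,9(10)-dien-8-one, via mixed anhydride 32 (not isolated)
Conditions: 2,4,6-Cl3C6H2COCl, Et3N, toluene, 23 °C; then 25, DMAP, toluene, 23 → 60 °C
Reagents that add atoms: none
Why: Yamaguchi esterification: the mixed anhydride and DMAP form an acylpyridinium ion reactive enough for a hindered axial secondary alcohol. O3 is the only free hydroxyl, so no site selectivity is needed.

Step 22
Reactants: 33 4β,5β-dimethyl-3β-[(2E,4E,6S)-6-methylocta-2,4-dienoyloxy]-2α-triethylsilyloxy-7-triisopropylsilyloxydecala-6,9(10)-dien-8-one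
Product: 34 septeremophilane G [(1R,2R,3R,8aS)-3,7-dihydroxy-1,8a-dimethyl-6-oxo-1,2,3,4,6,8a-hexahydronaphthalen-2-yl (2E,4E,6S)-6-methylocta-2,4-dienoate]
Conditions: HF·pyridine, pyridine–THF, 0 → 23 °C
Reagents that add atoms: none
Why: Fluoride-mediated cleavage of both silicon–oxygen bonds (alkyl triethylsilyl ether and triisopropylsilyl enol ether) in a buffered, weakly acidic medium that neither hydrolyses the dienoate nor opens the dienone. Acyl migration from O3 to O2 is not expected because the trans-diaxial pair cannot form the cyclic intermediate.

## Compound list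

1 | 2-methylcyclohexane-1,3-dione | CC1C(=O)CCCC1=O | starting material
2 | 3-isobutoxy-2-methylcyclohex-2-en-1-one | CC(C)COC1=C(C)C(=O)CCC1 | intermediate
3 | allyl chloroformate | C=CCOC(=O)Cl | starting material
4 | lithium 5-isobutoxy-6-methylcyclohexa-1,5-dien-1-olate | [Li+].[O-]C1=CCCC(OCC(C)C)=C1C | intermediate
5 | allyl 5-isobutoxy-6-methylcyclohexa-1,5-dien-1-yl carbonate | C=CCOC(=O)OC1=CCCC(OCC(C)C)=C1C | intermediate
6 | (R)-6-allyl-3-isobutoxy-2-methylcyclohex-2-en-1-one | CC(C)COC1=C(C)C(=O)[C@@H](CC=C)CC1 | intermediate
7 | (6R)-6-allyl-3-isobutoxy-1,2-dimethylcyclohex-2-en-1-ol (C1 epimers, formed as the lithium alkoxide) | CC(C)COC1=C(C)C(C)(O)[C@@H](CC=C)CC1 | intermediate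
8 | (R)-4-allyl-2,3-dimethylcyclohex-2-en-1-one | CC1=C(C)C(=O)CC[C@@H]1CC=C | intermediate
9 | (R)-2-(2,3-dimethyl-4-oxocyclohex-2-en-1-yl)acetaldehyde | CC1=C(C)C(=O)CC[C@@H]1CC=O | intermediate
10 | ethynylmagnesium bromide | C#C[Mg]Br | starting material
11 | (4R)-4-(2-hydroxybut-3-yn-1-yl)-2,3-dimethylcyclohex-2-en-1-one (carbinol epimers) | CC1=C(C)C(=O)CC[C@@H]1CC(O)C#C | intermediate
12 | (R)-2,3-dimethyl-4-(2-oxobut-3-yn-1-yl)cyclohex-2-en-1-one | CC1=C(C)C(=O)CC[C@@H]1CC(=O)C#C | intermediate
13 | (R)-4-[(Z)-4-iodo-2-oxobut-3-en-1-yl]-2,3-dimethylcyclohex-2-en-1-one | CC1=C(C)C(=O)CC[C@@H]1CC(=O)/C=C\I | intermediate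
14 | cis-fused 4β,5β-dimethyl-10β-H-decal-6-ene-3,8-dione, (1R,4aR,8aR)-1,8a-dimethyl-1,3,4,4a,5,8a-hexahydronaphthalene-2,6-dione | O=C1CC[C@@H]2CC(=O)C=C[C@]2(C)[C@H]1C | intermediate
15 | 3,3-ethylenedioxy-4β,5β-dimethyl-10β-H-decal-6-en-8-one | O1CCOC12CC[C@@H]3CC(=O)C=C[C@]3(C)[C@H]2C | intermediate
16 | 3,3-ethylenedioxy-4β,5β-dimethyl-8-trimethylsilyloxy-10β-H-decala-6,8-diene | O1CCOC12CC[C@@H]3C=C(O[Si](C)(C)C)C=C[C@]3(C)[C@H]2C | intermediate
17 | 3,3-ethylenedioxy-4β,5β-dimethyldecala-6,9(10)-dien-8-one | O1CCOC12CCC3=CC(=O)C=C[C@]3(C)[C@H]2C | intermediate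
18 | 6,7-epoxy-3,3-ethylenedioxy-4β,5β-dimethyldecal-9(10)-en-8-one (epoxide configuration not fixed) | O1CCOC12CCC3=CC(=O)C4OC4[C@]3(C)[C@H]2C | intermediate
19 | 3,3-ethylenedioxy-7-hydroxy-4β,5β-dimethyldecala-6,9(10)-dien-8-one | O1CCOC12CCC3=CC(=O)C(O)=C[C@]3(C)[C@H]2C | intermediate
20 | 3,3-ethylenedioxy-4β,5β-dimethyl-7-triisopropylsilyloxydecala-6,9(10)-dien-8-one | O1CCOC12CCC3=CC(=O)C(O[Si](C(C)C)(C(C)C)C(C)C)=C[C@]3(C)[C@H]2C | intermediate
21 | 4β,5β-dimethyl-7-triisopropylsilyloxydecala-6,9(10)-diene-3,8-dione | O=C1CCC2=CC(=O)C(O[Si](C(C)C)(C(C)C)C(C)C)=C[C@]2(C)[C@H]1C | intermediate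
22 | sodium Δ2-enolate of 21 | [Na+].[O-]C1=CCC2=CC(=O)C(O[Si](C(C)C)(C(C)C)C(C)C)=C[C@]2(C)[C@H]1C | intermediate
23 | 2α-hydroxy-4β,5β-dimethyl-7-triisopropylsilyloxydecala-6,9(10)-diene-3,8-dione | O=C1[C@H](O)CC2=CC(=O)C(O[Si](C(C)C)(C(C)C)C(C)C)=C[C@]2(C)[C@H]1C | intermediate
24 | 2α,3β-dihydroxy-4β,5β-dimethyl-7-triisopropylsilyloxydecala-6,9(10)-dien-8-one | O[C@H]1[C@H](O)CC2=CC(=O)C(O[Si](C(C)C)(C(C)C)C(C)C)=C[C@]2(C)[C@H]1C | intermediate
25 | 3β-hydroxy-4β,5β-dimethyl-2α-triethylsilyloxy-7-triisopropylsilyloxydecala-6,9(10)-dien-8-one | O[C@H]1[C@H](O[Si](CC)(CC)CC)CC2=CC(=O)C(O[Si](C(C)C)(C(C)C)C(C)C)=C[C@]2(C)[C@H]1C | intermediate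
26 | (S)-2-methylbutan-1-ol | CC[C@H](C)CO | starting material
27 | triethyl (E)-4-phosphonocrotonate | CCOC(=O)/C=C/CP(=O)(OCC)OCC | starting material
28 | (S)-2-methylbutanal | CC[C@H](C)C=O | intermediate
29 | lithiated triethyl (E)-4-phosphonocrotonate | [Li+].CCOC(=O)/C=C/[CH-]P(=O)(OCC)OCC | intermediate
30 | ethyl (2E,4E,6S)-6-methylocta-2,4-dienoate | CC[C@H](C)/C=C/C=C/C(=O)OCC | intermediate
31 | (2E,4E,6S)-6-methylocta-2,4-dienoic acid | CC[C@H](C)/C=C/C=C/C(=O)O | intermediate
32 | (2E,4E,6S)-6-methylocta-2,4-dienoic 2,4,6-trichlorobenzoic anhydride | CC[C@H](C)/C=C/C=C/C(=O)OC(=O)c1c(Cl)cc(Cl)cc1Cl | intermediate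
33 | 4β,5β-dimethyl-3β-[(2E,4E,6S)-6-methylocta-2,4-dienoyloxy]-2α-triethylsilyloxy-7-triisopropylsilyloxydecala-6,9(10)-dien-8-one | CC[C@H](C)/C=C/C=C/C(=O)O[C@H]1[C@H](O[Si](CC)(CC)CC)CC2=CC(=O)C(O[Si](C(C)C)(C(C)C)C(C)C)=C[C@]2(C)[C@H]1C | intermediate
34 | septeremophilane G | CC[C@H](C)/C=C/C=C/C(=O)O[C@H]1[C@H](O)CC2=CC(=O)C(O)=C[C@]2(C)[C@H]1C | target

## Step count and least certain steps

Total: 22 steps. Longest linear sequence: 20 steps (steps 1–18, 21 and 22, from 1); acid 31 is made in two steps (19 and 20) and joined in step 21.

Step 9 (key step). Migratory insertion into a tetrasubstituted enone is slow, so hydride transfer to the alkenylpalladium may come first and remove iodine without ring closure. β-Hydride elimination toward C15 may compete with reduction. If the palladium enolate is protonated and not reduced, the configuration at C4 may erode; the two C4 epimers are separable and interconvert through the enolate, so this would cost material but not the route. Fallback: from 13, a stoichiometric nickel-mediated conjugate cyclisation (Ni(cod)2, Et3N, MeCN, 23 °C). The C–I bond adds to zerovalent nickel, the alkenylnickel inserts the enone in the same 6-exo sense, and the nickel enolate is protonated on work-up. No hydride donor is present, so reduction cannot precede cyclisation. The fallback returns to the route at 14 and passes through no compound outside the list (F0).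

Step 3. Facial discrimination of an enolate that gives an α′-tertiary (not quaternary) centre may be modest, and proton exchange between product and enolate may lower the enantiomeric purity further. Fallback: from 2, deprotonation with LiN(i-Pr)2 and alkylation with allyl bromide gives racemic 6-allyl-3-isobutoxy-2-methylcyclohex-2-en-1-one F1. Its enantiomers are separated by preparative chromatography on a chiral stationary phase, and the (R)-enantiomer re-enters the route as 6.

Step 13. Hydroxide may add reversibly at C10 or cleave the ring in place of opening the epoxide at C7, and the hindered C6 oxygen may be slow to leave. Fallback: from 17, the disubstituted C6=C7 olefin is hydrogenated selectively with RhCl(PPh3)3 and H2 to give 3,3-ethylenedioxy-4β,5β-dimethyldecal-9(10)-en-8-one F2. Kinetic α′-enolisation (LiN(i-Pr)2, −78 °C) and Davis oxaziridine give 3,3-ethylenedioxy-7-hydroxy-4β,5β-dimethyldecal-9(10)-en-8-one F3. Dess–Martin oxidation gives the 7,8-dione, which enolises toward C6 and is 19.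

Step 16. Proton transfer may move the negative charge to C1 (the γ position of the dienone), the oxidant may approach the β face, or the enolate may add to the sulfonimine by-product. Fallback: from 21, deprotonation with LiN(i-Pr)2 in the presence of Me3SiCl traps the kinetic enolate at once as 4β,5β-dimethyl-3-trimethylsilyloxy-7-triisopropylsilyloxydecala-2,6,9(10)-trien-8-one F4. Rubottom oxidation with dimethyldioxirane at −78 °C (the small, neutral oxidant epoxidises the electron-rich enol ether on the α face) and mild acid work-up give 23.

Step 21. Acylation of the axial, doubly flanked O3 may be so slow that the activated dienoyl species is deprotonated at its ε carbon (loss of olefin geometry and of the side-chain stereocentre), or that a silyl group migrates. Fallback: from 25, the small, ketene-forming diethylphosphonoacetic acid with DCC and catalytic DMAP gives 3β-(diethylphosphonoacetoxy)-4β,5β-dimethyl-2α-triethylsilyloxy-7-triisopropylsilyloxydecala-6,9(10)-dien-8-one F5. Aldehyde 28 is homologated with (triphenylphosphoranylidene)acetaldehyde to (S,E)-4-methylhex-2-enal F6. A Horner–Wadsworth–Emmons reaction of F5 with F6 (LiCl, DBU, MeCN) builds the dienoate on the ring and returns to the route at 33.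

## Further compounds

F0 | step 9 | none | none
F1 | step 3 | racemic 6-allyl-3-isobutoxy-2-methylcyclohex-2-en-1-one | CC(C)COC1=C(C)C(=O)C(CC=C)CC1
F2 | step 13 | 3,3-ethylenedioxy-4β,5β-dimethyldecal-9(10)-en-8-one | O1CCOC12CCC3=CC(=O)CC[C@]3(C)[C@H]2C
F3 | step 13 | 3,3-ethylenedioxy-7-hydroxy-4β,5β-dimethyldecal-9(10)-en-8-one (C7 epimers) | O1CCOC12CCC3=CC(=O)C(O)C[C@]3(C)[C@H]2C
F4 | step 16 | 4β,5β-dimethyl-3-trimethylsilyloxy-7-triisopropylsilyloxydecala-2,6,9(10)-trien-8-one | C[Si](C)(C)OC1=CCC2=CC(=O)C(O[Si](C(C)C)(C(C)C)C(C)C)=C[C@]2(C)[C@H]1C
F5 | step 21 | 3β-(diethylphosphonoacetoxy)-4β,5β-dimethyl-2α-triethylsilyloxy-7-triisopropylsilyloxydecala-6,9(10)-dien-8-one | CCOP(=O)(OCC)CC(=O)O[C@H]1[C@H](O[Si](CC)(CC)CC)CC2=CC(=O)C(O[Si](C(C)C)(C(C)C)C(C)C)=C[C@]2(C)[C@H]1C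
F6 | step 21 | (S,E)-4-methylhex-2-enal | CC[C@H](C)/C=C/C=O
A1 | alternative 1 | (7E)-9-(tert-butyldimethylsilyloxy)-4,5-(isopropylidenedioxy)-2-methyldeca-1,7,9-trien-3-one (trans-dioxolane) | CC1(C)O[C@@H]([C@H](O1)C/C=C/C(=C)O[Si](C)(C)C(C)(C)C)C(=O)C(C)=C
A2 | alternative 1 | cis-fused 2,3-O-isopropylidene-5-methyl-8-(tert-butyldimethylsilyloxy)decal-8-en-4-one | CC1(C)O[C@H]2[C@H](O1)C[C@@H]1C=C(O[Si](C)(C)C(C)(C)C)CC[C@]1(C)C2=O
A3 | alternative 2 | N-phthalimidoyl 3,4-O-isopropylidene-3,4-dihydroxy-5-(1-methyl-4-oxocyclohexa-2,5-dien-1-yl)hexanoate | CC1(C)O[C@H]([C@H](C)C2(C)C=CC(=O)C=C2)[C@H](O1)CC(=O)ON1C(=O)c2ccccc2C1=O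
A4 | alternative 2 | cis-fused 2,3-O-isopropylidene-4,5-dimethyldecal-6-en-8-one | CC1(C)O[C@H]2[C@H](O1)C[C@@H]1CC(=O)C=C[C@]1(C)[C@H]2C
A5 | alternative 3 | 2-(4-methoxybenzyloxy)-3-[4-(tert-butyldimethylsilyloxy)-1-methyl-2-methylenecyclohex-3-en-1-yl]butanal | C=C1C=C(O[Si](C)(C)C(C)(C)C)CC[C@]1(C)[C@@H](C)[C@@H](OCc1ccc(OC)cc1)C=O
A6 | alternative 3 | 2α-hydroxy-3β-(4-methoxybenzyloxy)-4β,5β-dimethyldecal-9-en-8-one | COc1ccc(CO[C@H]2[C@H](O)CC3=CC(=O)CC[C@]3(C)[C@H]2C)cc1
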